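From 5.00 h to 10.0 h, J's rise per hour, divided by the D standing at that moment, holds still between the oak and birch runs although their E charges differ, so that invariant is what I watch.

| flask | E | Q | remark | time |
|---|---|---|---|---|
| oak | 0.14 M | 0.030 M | run made earlier |  |
| birch | 0.22 M | 0.030 M | run made earlier |  |
| flask | 0.10 M | 0.0300 M |  | 12 h |
- oak (time / h: J / %, D / %): 2.50: 2.7, 8.0; 5.00: 7.8, 9.9; 8.00: 13.5, 9.3; 10.0: 17.6, 9.3
- birch (time / h: J / %, D / %): 2.50: 2.9, 9.1; 5.00: 8.9, 11.4; 8.00: 14.6, 10.9; 10.0: 19.8, 10.0

(standard deviation of a reading: 0.5 percentage points)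
- ratio of J to D at 20 min
- ratio of J to D at 2.0 h
- ratio of J to D at 12 h


In the oak run, from 5.00 h to 10.0 h, J gains 9.8 percentage points over a mean D of 9.60%. D over J's hourly rise, turned into a half-life, gives 3.40 h, my reading of the half-life of D on its way to J. One run could flatter that, but birch gives 3.40 h.

While D climbs from nothing, J over D should grow as half the elapsed time's share of that rate, which gives 0.0340 at 20 min. The same line gives 0.255 at 2.50 h, yet oak reads 0.338 there, so I distrust the line once D bends. For 2.0 h I scale that oak reading by time instead and get 0.270.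

For 12 h, the flask's smaller charge worries me. But oak and birch read 1.89 and 1.98 at 10.0 h, and a factor shared by J and D cancels in their ratio, so I start from oak. Steady D gives 2.30. Birch's D sags, though, and carrying that sag forward gives 2.45, which I commit to.

The forecast, reading the curves as “D as an intermediate”, says 0.035, 0.24 and 2.3, the last lower than mine.

The flask gives 0.0366, 0.250 and 2.49.

    E ⇌ L (K = 0.430, k = 1.14 × 10⁻⁴ s⁻¹)
    E → D (k = 2.41 × 10⁻⁵ s⁻¹)
    L ⇌ Z (K = 1.70, k = 3.23 × 10⁻⁴ s⁻¹)
    Z ⇌ G (K = 0.362, k = 0.00240 s⁻¹)
    D → J (k = 5.77 × 10⁻⁵ s⁻¹)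
    E + Q → X (k = 0.216 L mol⁻¹ s⁻¹)

From 6.00 h to 12.0 h in this flask, the half-life on mean D predicts 10.4% of new J, and J gains 11 points. The neighbour flask holds 0.12 M of Q, and there E, the limiting reagent, stands at 0% by 12.0 h. I count its D as made in the first minutes and then halving every 3.40 h, which gives 0.503 at 2.0 h and 10.5 at 12 h. The neighbour gives 0.500 and 10.7, with D at 0.0170% against J at 0.181% after 12.0 h.

The data were generated by integration for substances that don't exist, noise included.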